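**Plan**

- Enabling feature: ring B (C5–C10) carries the C7=C8–C17O2H unit. An enoic acid of this kind is what remains of a C8 malonate with an oxygen at C7 once one carboxyl carbon and that oxygen are lost. Ring B can therefore be cut at C9–C10 and C7–C8 into a 1-silyloxy diene on ring A (C10=C5–C6=C7–OSi) and an alkylidene malonate (C9=C8) that already holds the C11–C16 chain.
- Retrosynthetic cuts, in order: the C15 acetate and C17 ester adjustments; the C7=C8 alkene (back to the 7-silyloxy 8,8-diester); the C5–H bond (back to the 5-ene); the two ring B bonds C9–C10 and C7–C8; then C8=C9 (Knoevenagel) and the trisubstituted alkene of citronellol (ozonolysis).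
- Forward: ring A is bought as β-homocyclocitral and silylated. The chain aldehyde from (S)-citronellol is condensed with dimethyl malonate. Ring B closes and the chain is joined in one step. Hydrogen-atom-transfer (HAT) hydrogenation, dealkoxycarbonylative elimination, saponification and acetylation follow.
- Stereochemistry: C13 comes from (S)-citronellol, C9 from the chiral copper catalyst, C10 (and the transient C7) from the exo, suprafacial course of the ring closure, and C5 from HAT reduction to the trans-decalin.

Key step: step 5

Remark on numbering: labdane numbering is used for all skeletal atoms; α is the face opposite the C10 methyl group.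

Assumption: the (S,S)-tert-butyl bis(oxazoline) copper complex is taken to leave the Si face of C9 of the chelated alkylidene malonate open; if the sense of induction is the opposite, the equally available (R,R)-ligand is used in step 5 and nothing else changes.

**Step 1**
Reactants: 1 β-homocyclocitral
Product: 2 tert-butyldimethylsilyl (E)-dienol ether of β-homocyclocitral
Conditions: TBSOTf, Et3N, CH2Cl2, 0 °C → rt
Reagents that add atoms: tert-butyldimethylsilyl triflate, CC(C)(C)[Si](C)(C)OS(=O)(=O)C(F)(F)F
Why: Soft enolisation (silyl triflate/amine) of an aldehyde whose α-CH2 is also allylic should give the conjugated 1-silyloxy diene by O-silylation and α-deprotonation; the (E)-enol ether, in which the silyloxy group avoids the 2,6,6-trimethylcyclohexenyl group, is expected to predominate and is the isomer carried on.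

**Step 2**
Reactants: 3 (S)-citronellol
Product: 4 (S)-citronellyl acetate
Conditions: Ac2O, pyridine, DMAP (cat.), CH2Cl2, rt
Reagents that add atoms: acetic anhydride, CC(=O)OC(C)=O
Why: DMAP-catalysed acylation of a primary alcohol, which leaves the C13 stereocentre untouched.

**Step 3**
Reactants: 4 (S)-citronellyl acetate
Product: 6 (3S)-3-methyl-6-oxohexyl acetate, via secondary ozonide 5 (not isolated)
Conditions: O3, CH2Cl2, −78 °C; then PPh3, −78 °C → rt
Reagents that add atoms: ozone, [O-][O+]=O
Why: Ozonolysis with reductive work-up (Criegee mechanism) cleaves the only alkene to the aldehyde and acetone without affecting the acetate or the remote stereocentre.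

**Step 4**
Reactants: 6 (3S)-3-methyl-6-oxohexyl acetate; 7 dimethyl malonate
Product: 8 dimethyl 2-[(4S)-6-acetoxy-4-methylhexylidene]malonate
Conditions: TiCl4, pyridine, THF, 0 °C → rt
Reagents that add atoms: none
Why: The TiCl4/pyridine variant of the Knoevenagel condensation converts enolisable aliphatic aldehydes into alkylidene malonates at low temperature, and the two identical ester groups mean that no alkene geometry arises.

**Step 5**
Reactants: 2 tert-butyldimethylsilyl (E)-dienol ether of β-homocyclocitral; 8 dimethyl 2-[(4S)-6-acetoxy-4-methylhexylidene]malonate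
Product: 9 ring B cycloadduct, dimethyl (13S)-15-acetoxy-7α-(tert-butyldimethylsilyloxy)-17-norlabd-5-ene-8,8-dicarboxylate (9α-H, 10β-CH3)
Conditions: 2 (1.5 equiv), [Cu((S,S)-t-Bu-box)](SbF6)2 (10 mol %, made from CuCl2, the ligand and AgSbF6; t-Bu-box = 2,2'-isopropylidenebis(4-tert-butyl-2-oxazoline)), CH2Cl2, −40 °C → rt
Reagents that add atoms: none
Why: Proposed new method: the bis(oxazoline)-bound Cu(SbF6)2 chelates both ester carbonyls of 8 and makes C9 strongly electrophilic, the electron-rich C10 terminus of siloxydiene 2 adds to C9 (vinylogous Mukaiyama–Michael), and the copper malonate carbon C8 then closes on the silyloxocarbenium carbon C7, either as one asynchronous [4+2] event or in two stages, silicon staying on oxygen because no alcohol additive is present. The closest known reactions are the enantioselective Mukaiyama–Michael additions of enolsilanes to alkylidene malonates and the Diels–Alder reactions of chelating dienophiles under the same divalent-copper bis(oxazoline) catalysts; what is new is a fully substituted nucleophilic diene terminus that must create the quaternary C10. Ring B closes as a six-membered carbocycle, formally a normal-demand [4+2] cycloaddition and in the stepwise picture a 6-(enolexo)-exo-trig attack of the malonate on C7. C9 is set by the ligand, whose tert-butyl groups should leave only the Si face of C9 open; C10 follows from the exo placement of the side chain, away from ring A and the C4 methyls and therefore cis to the C10 methyl; C7 follows from suprafacial addition to the (E)-dienol ether, which puts the silyloxy group trans to the C10 methyl. The step needs regioselectivity (C10 to C9, C7 to C8), secured by the oxygen donor at C7 and the polarisation of the acceptor, and carbon rather than oxygen closure of the malonate, favoured because C7 is an unhindered CH terminus whereas oxygen closure would have to occur at C5 between two quaternary carbons; the double activation and two-point binding of the acceptor are what should compensate for the hindered C10.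

**Step 6**
Reactants: 9 ring B cycloadduct
Product: 10 dimethyl (13S)-15-acetoxy-7α-(tert-butyldimethylsilyloxy)-17-norlabdane-8,8-dicarboxylate (5α-H, 9α-H, 10β-CH3)
Conditions: Mn(dpm)3 (10 mol %; dpm = dipivaloylmethanate), PhSiH3, t-BuOOH, i-PrOH, rt
Reagents that add atoms: none
Why: Manganese-hydride HAT hydrogenation adds a hydrogen atom to C6 and then reduces the tertiary C5 radical by axial delivery on the face opposite the C10 methyl, which should give the trans-decalin (5α-H) at an alkene that is flanked by the quaternary C4 and C10 and is therefore slow on metal surfaces; esters, acetate and silyl ether are inert.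

**Step 7**
Reactants: 10 saturated 7α-silyloxy 8,8-diester
Product: 12 methyl (5S,9R,10S,13S)-15-acetoxylabd-7-en-17-oate, via lithium 8β-carboxylate 11 (not isolated)
Conditions: LiCl (3 equiv), H2O (2 equiv), DMSO, 150 °C
Reagents that add atoms: none
Why: In this Krapcho dealkoxycarbonylation chloride demethylates one ester by SN2, and carboxylate 11, whose C8–CO2 bond is anti-periplanar to the axial 7α-silyloxy group, should lose CO2 with expulsion of silanolate (decarboxylative anti elimination, or E1cB from the ester enolate) to give the conjugated 7-ene ester, the released CO2 buffering the silanolate.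

**Step 8**
Reactants: 12 methyl (5S,9R,10S,13S)-15-acetoxylabd-7-en-17-oate
Product: 13 (5S,9R,10S,13S)-15-hydroxylabd-7-en-17-oic acid
Conditions: KOH, MeOH/H2O, 70 °C; then 1 M HCl
Reagents that add atoms: potassium hydroxide, [K+].[OH-]
Why: Saponification (BAc2) of the hindered conjugated methyl ester needs hot hydroxide, which also removes the C15 acetate (hence the separate final acetylation); the alkene stays in conjugation and no stereocentre is acidic.

**Step 9**
Reactants: 13 (5S,9R,10S,13S)-15-hydroxylabd-7-en-17-oic acid
Product: 15 (5S,9R,10S,13S)-15-acetoxylabd-7-en-17-oic acid (CNP0412535.1), via mixed acetic anhydride 14 (not isolated)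
Conditions: Ac2O, pyridine, DMAP (cat.), CH2Cl2, 0 °C → rt; then H2O/THF, rt
Reagents that add atoms: acetic anhydride, CC(=O)OC(C)=O
Why: Acylation of the primary alcohol with acetic anhydride is routine, and the carboxyl group can form at most the mixed anhydride 14, which the aqueous quench should hydrolyse at the acetyl carbonyl so that only O15 stays acetylated.

**Compound list**

1 | β-homocyclocitral, (2,6,6-trimethylcyclohex-1-en-1-yl)acetaldehyde | CC1=C(CC=O)C(C)(C)CCC1 | starting material
2 | tert-butyl(dimethyl){[(E)-2-(2,6,6-trimethylcyclohex-1-en-1-yl)ethenyl]oxy}silane | CC1=C(/C=C/O[Si](C)(C)C(C)(C)C)C(C)(C)CCC1 | intermediate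
3 | (S)-citronellol, (3S)-3,7-dimethyloct-6-en-1-ol | OCC[C@@H](C)CCC=C(C)C | starting material
4 | (S)-citronellyl acetate | CC(=O)OCC[C@@H](C)CCC=C(C)C | intermediate
5 | secondary ozonide of 4 (3,3-dimethyl-1,2,4-trioxolane, both configurations at the ring CH) | CC(=O)OCC[C@@H](C)CCC1OOC(C)(C)O1 | intermediate
6 | (3S)-3-methyl-6-oxohexyl acetate | CC(=O)OCC[C@@H](C)CCC=O | intermediate
7 | dimethyl malonate | COC(=O)CC(=O)OC | starting material
8 | dimethyl 2-[(4S)-6-acetoxy-4-methylhexylidene]malonate | CC(=O)OCC[C@@H](C)CCC=C(C(=O)OC)C(=O)OC | intermediate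
9 | dimethyl (13S)-15-acetoxy-7α-(tert-butyldimethylsilyloxy)-17-norlabd-5-ene-8,8-dicarboxylate (9α-H, 10β-CH3) | CC(=O)OCC[C@@H](C)CC[C@H]1C(C(=O)OC)(C(=O)OC)[C@H](O[Si](C)(C)C(C)(C)C)C=C2C(C)(C)CCC[C@]12C | intermediate
10 | dimethyl (13S)-15-acetoxy-7α-(tert-butyldimethylsilyloxy)-17-norlabdane-8,8-dicarboxylate (5α-H, 9α-H, 10β-CH3) | CC(=O)OCC[C@@H](C)CC[C@H]1C(C(=O)OC)(C(=O)OC)[C@H](O[Si](C)(C)C(C)(C)C)C[C@H]2C(C)(C)CCC[C@]12C | intermediate
11 | lithium 8β-carboxylate of 10 (8α-CO2CH3 retained) | [Li+].CC(=O)OCC[C@@H](C)CC[C@H]1[C@@](C(=O)OC)(C(=O)[O-])[C@H](O[Si](C)(C)C(C)(C)C)C[C@H]2C(C)(C)CCC[C@]12C | intermediate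
12 | methyl (5S,9R,10S,13S)-15-acetoxylabd-7-en-17-oate | CC(=O)OCC[C@@H](C)CC[C@H]1C(C(=O)OC)=CC[C@H]2C(C)(C)CCC[C@]12C | intermediate
13 | (5S,9R,10S,13S)-15-hydroxylabd-7-en-17-oic acid | OCC[C@@H](C)CC[C@H]1C(C(=O)O)=CC[C@H]2C(C)(C)CCC[C@]12C | intermediate
14 | mixed anhydride of 15 with acetic acid (at C17) | CC(=O)OCC[C@@H](C)CC[C@H]1C(C(=O)OC(C)=O)=CC[C@H]2C(C)(C)CCC[C@]12C | intermediate
15 | (5S,9R,10S,13S)-15-acetoxylabd-7-en-17-oic acid | CC(=O)OCC[C@@H](C)CC[C@H]1C(C(=O)O)=CC[C@H]2C(C)(C)CCC[C@]12C | target

**Step count**

Total: 9 steps. Longest linear sequence: 8 steps (steps 2–9, from (S)-citronellol).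

**Steps most likely to fail**

Step 5. The fully substituted C10 terminus may add too slowly, so that protodesilylation of the diene or isomerisation of the alkylidene malonate takes over. Ring closure may stall at the open-chain adduct or take place through oxygen. Face discrimination at C9 may be poor because the C9 substituent is an unbranched chain, the least favourable class for this catalyst family. The fallback uses auxiliary control and known reactions; it sets out from aldehyde 6 and diene 2 and comes back at hydroxy acid 13. A Horner–Wadsworth–Emmons reaction of 6 under Masamune–Roush conditions (LiCl, i-Pr2NEt, MeCN) with diethyl {2-[(4R)-4-benzyl-2-oxooxazolidin-3-yl]-2-oxoethyl}phosphonate would give the (E)-N-enoyl oxazolidinone F1. A Me2AlCl-promoted, auxiliary-controlled Diels–Alder reaction with 2 (CH2Cl2, −78 → −30 °C; acyl group endo, chain exo, diene on the face away from the benzyl group, which is the Si face of C9) would give the 8α-acyl cycloadduct F2. HAT hydrogenation as in step 6 would give the 5α-H imide F3. DBU (toluene, 80 °C) would remove silanol across the trans-diaxial H8/7-OSi pair to give the ring enoyl imide F4. LiOH/H2O2 (THF/H2O, 0 °C) would then cleave auxiliary and acetate to give 13, which goes on to step 9.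

Step 6. Hydrogen may be delivered to the C5 radical from the β face, giving the cis-decalin, or hydrogen-atom transfer to the crowded alkene may be sluggish. The fallback replaces radical control by hydroxyl direction; it sets out from cycloadduct 9 and comes back at methyl enoate 12. HF·pyridine (THF/pyridine, 0 °C → rt) would give the 7α-allylic alcohol F5. Its hydroxyl group should steer hydrogenation with [Ir(cod)(PCy3)(py)]PF6 (H2, CH2Cl2, rt) to the α face, giving the 5α-H hydroxy diester F6. Mesylation (MsCl, Et3N, CH2Cl2, 0 °C) would give mesylate F7. LiCl in wet DMSO at 140 °C would then bring about dealkoxycarbonylation with loss of methanesulfonate to give 12, so that step 7 is bypassed as well.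

Step 7. The silyl ether may be cleaved before demethylation, after which retro-aldol opening of ring B can follow, or the ester enolate may be protonated without losing silanolate. The fallback changes the leaving group; it sets out from 10 and comes back at 12. Ac2O with catalytic FeCl3 (0 °C) would exchange the silyl ether directly for an acetate, giving the 7α-acetoxy diester F8. LiCl in wet DMSO at 150 °C would then effect dealkoxycarbonylation with loss of acetate to give 12.

**Further compounds**

F1 | step 5 | (4R)-3-[(2E,6S)-8-acetoxy-6-methyloct-2-enoyl]-4-benzyloxazolidin-2-one | CC(=O)OCC[C@@H](C)CC/C=C/C(=O)N1[C@H](Cc2ccccc2)COC1=O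
F2 | step 5 | 8α-acyl cycloadduct: (13S)-15-acetoxy-7α-(tert-butyldimethylsilyloxy)labd-5-en-17-oyl imide of (4R)-4-benzyloxazolidin-2-one (8β-H, 9α-H, 10β-CH3) | CC(=O)OCC[C@@H](C)CC[C@H]1[C@H](C(=O)N3[C@H](Cc4ccccc4)COC3=O)[C@H](O[Si](C)(C)C(C)(C)C)C=C2C(C)(C)CCC[C@]12C
F3 | step 5 | 5α-H imide: (13S)-15-acetoxy-7α-(tert-butyldimethylsilyloxy)labdan-17-oyl imide of (4R)-4-benzyloxazolidin-2-one (5α-H, 8β-H, 9α-H) | CC(=O)OCC[C@@H](C)CC[C@H]1[C@H](C(=O)N3[C@H](Cc4ccccc4)COC3=O)[C@H](O[Si](C)(C)C(C)(C)C)C[C@H]2C(C)(C)CCC[C@]12C
F4 | step 5 | ring enoyl imide: (5S,9R,10S,13S)-15-acetoxylabd-7-en-17-oyl imide of (4R)-4-benzyloxazolidin-2-one | CC(=O)OCC[C@@H](C)CC[C@H]1C(C(=O)N3[C@H](Cc4ccccc4)COC3=O)=CC[C@H]2C(C)(C)CCC[C@]12C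
F5 | step 6 | dimethyl (13S)-15-acetoxy-7α-hydroxy-17-norlabd-5-ene-8,8-dicarboxylate | CC(=O)OCC[C@@H](C)CC[C@H]1C(C(=O)OC)(C(=O)OC)[C@H](O)C=C2C(C)(C)CCC[C@]12C
F6 | step 6 | dimethyl (13S)-15-acetoxy-7α-hydroxy-17-norlabdane-8,8-dicarboxylate (5α-H) | CC(=O)OCC[C@@H](C)CC[C@H]1C(C(=O)OC)(C(=O)OC)[C@H](O)C[C@H]2C(C)(C)CCC[C@]12C
F7 | step 6 | dimethyl (13S)-15-acetoxy-7α-(methanesulfonyloxy)-17-norlabdane-8,8-dicarboxylate (5α-H) | CC(=O)OCC[C@@H](C)CC[C@H]1C(C(=O)OC)(C(=O)OC)[C@H](OS(C)(=O)=O)C[C@H]2C(C)(C)CCC[C@]12C
F8 | step 7 | dimethyl (13S)-7α,15-diacetoxy-17-norlabdane-8,8-dicarboxylate (5α-H) | CC(=O)OCC[C@@H](C)CC[C@H]1C(C(=O)OC)(C(=O)OC)[C@H](OC(C)=O)C[C@H]2C(C)(C)CCC[C@]12C
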